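The data are calculated with constants of no real substance; scatter was added.

Hours are the unit of these closed flasks, in which starting material and reagent make product under free catalyst at one temperature.

| flask | starting material | reagent | free catalyst | time |
|---|---|---|---|---|
| birch | 200 mM | 400 mM | 0.400 mM |  |
| ash | 100 mM | 300 mM | 0.400 mM |  |
| elm | 100 mM | 400 mM | 0.400 mM |  |
| maple | 200 mM | 800 mM | 0.400 mM |  |
| larch | 57.0 mM | 400 mM | 0.400 mM | 3.7 h |

- birch run (time / h: [product] / mM): 0.21: 38.5; 0.64: 53.0; 1.2: 56.9; 1.9: 60.7; 2.8: 62.1; 3.7: 62.8
- ash run (time / h: [product] / mM): 0.21: 16.1; 0.64: 22.7; 1.2: 25.9; 1.9: 28.3; 2.8: 28.2; 3.7: 29.2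
- elm run (time / h: [product] / mM): 0.21: 22.9; 0.64: 29.9; 1.2: 31.4; 1.9: 35.3; 2.8: 36.6; 3.7: 36.6
- maple run (time / h: [product] / mM): 0.21: 68.9; 0.64: 92.3; 1.2: 101.5; 1.9: 105.2; 2.8: 106.7; 3.7: 107.8

(standard deviation of a reading: 0.6 mM)

- Overall: starting material + reagent -> product, with free catalyst as catalyst.
- Constant volume, constant temperature.
- A reading of a species includes what of it is bound.
- An order is taken over about fifteen percent of the charge, up and down.

- the power of [starting material] that the first rate follows, about the charge of the birch run; measure it at two percent of starting material made into product (one fixed amount of product, the same in the runs compared)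
- the power of [reagent] that the first rate follows, about the charge of the birch run; measure it at two percent of starting material made into product
- product in the larch run at 3.7 h, as a share of the starting material charged

The elm run shows the ladder of time scales. Its product grows at a mean 109 mM h⁻¹ up to 0.21 h, so the starting material charged would last 0.917 h at that pace, and the readings span 3.7 h. Yet the mean rate between 0.21 h and 0.64 h is 16.3 mM h⁻¹, a fall by a factor of 6.70, while [starting material]·[reagent], counted as charge minus product, falls from the start to 0.64 h by a factor of 1.54, far less. Something that carries the rate therefore fades on the fastest rung, before the charge could drain on the middle one, and on the slowest rung the last two elm readings stand equal within the scatter, with 363 mM of reagent still present.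

The work the catalyst delivers can be counted as its reach: ln([starting material]₀/([starting material]₀ − [product])) divided by the mean [reagent], which is a rate constant times active catalyst summed over time, 1.19 L mol⁻¹ in the elm run. Of this, 56.1% is delivered by 0.21 h. The ash run gives 1.21 L mol⁻¹ on less reagent, and the birch and maple runs give 1.02 L mol⁻¹ and 1.04 L mol⁻¹. Reach thus ignores the reagent, which points to order one in reagent, and it sinks as starting material doubles, which points to an order of about 0.778 in starting material. Extended linearly to the larch charge, reach becomes 1.28 L mol⁻¹, and with mean [reagent] near 389 mM this reckoning gives 39.1% product.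

The forecast, reasoning that “the rate is about first order in reagent”, gives 0.73 for starting material, lower than this reckoning, with 0.95 for reagent and 39.3% for larch.

The simulation gives 0.84, 1.0 and 40.0%.

    free catalyst + starting material ⇌ catalyst-substrate complex, settled at all times (1.310 L mol⁻¹)
    catalyst-substrate complex + reagent ⇌ ternary complex, settled at all times (1.750 L mol⁻¹)
    ternary complex → product + free catalyst (9324 h⁻¹)
    2 starting material → homo dimer (4.968 L mol⁻¹ h⁻¹)
    2 free catalyst → 2 spent catalyst (30020 L mol⁻¹ h⁻¹)

Read back, the larch run has a reach of 1.32 L mol⁻¹, against 1.28 L mol⁻¹ reckoned and 1.19 L mol⁻¹ in the elm run. The maple run, where product comes to half of the charge at 1.08 h, has by then used 89.0% of its reach. Free catalyst passing into spent catalyst is the main reason for the larch shortfall: without that step the larch run reaches 91.7% rather than 40.0%.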